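I had to decide whether to leave the west flask stirring to 2.0 h for more target or to work it up at once. That hung on whether the flat target readings were a true resting level.

| setting | west | flask |
|---|---|---|
| substrate | 20 mM | 20 mM |
| remark | the very flask that is asked about, followed so far |  |
| time |  | 2.0 h |

- west (time / min: target / %, substrate / %, homo dimer / %): 6.00: 10.8, 21.8, 28.3; 12.0: 12.1, 10.3, 29.9; 20.0: 10.2, 8.1, 32.0; 25.0: 11.0, 8.6, 32.1

(readings scatter by 1 percentage point)

- percent here means substrate units held: one homo dimer counts as two

* amount of target in the flask at 2.0 h, in percent of the substrate charged
* amount of substrate in the flask at 2.0 h, in percent of the substrate charged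
* amount of homo dimer in the flask at 2.0 h, in percent of the substrate charged
* amount of isomer of the product in the flask at 2.0 h, in percent of the substrate charged

Target alone told me little: its readings moved by about their scatter of 1 percentage point. So I divided target by substrate at each reading. In the west flask that quotient was 0.495 at 6.00 min. The pooled readings at 20.0 min and 25.0 min gave 1.27, which is more. I called this pooled figure ρ, the held ratio: target over substrate in one flask at one moment. It is a quasi-steady ratio read through that scatter.

The ratio marks a crossing. Before it, the west target readings climbed against substrate; after it, I reckoned target as ρ times substrate, so I took it to follow substrate. The west homo dimer readings still gained 2.2 points between 12.0 min and 25.0 min, so I took substrate units to be still leaving. I expected substrate to sink and target with it, so I judged waiting worthless and let the flask run on as a test.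

The forecast gave target 11%, substrate 7%, homo dimer 33% and isomer of the product 49%, saying “I expect little change by 2 h”. Its target is what taking over the last west reading gives. There I differed: on its own substrate, my ratio gives target 8.89%, which is less.

The flask gave target 4.64%, substrate 3.63%, homo dimer 38.1% and isomer of the product 19.4%.

    substrate ⇌ target (K = 1.90, k = 0.0590 min⁻¹)
    target ⇌ isomer of the product (K = 2.50, k = 0.0220 min⁻¹)
    isomer of the product ⇌ substrate (k = 0.0330 min⁻¹)
    substrate → decomposition product (k = 6.10 × 10⁻⁵ min⁻¹)
    2 substrate → homo dimer (k = 4.90 M⁻¹ min⁻¹)
    target → over-reaction product (k = 0.0370 min⁻¹)

The held ratio times that substrate gives target 4.61%. In the neighbour flask charged with 5.0 mM, it turns substrate 5.29% into target 6.72%, against the 6.66% that flask holds. Target sank along with substrate, and over-reaction product stood at 34.2% in the flask. With the path from target to over-reaction product taken away, the same flask holds target at 14.0% instead of 4.64%.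

The data are simulated for an exercise; scatter was added.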